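**Retrosynthetic overview**
- The (Z)-3-methylbuta-1,3-dienyl group at C8 of ring A is put on last, by Sonogashira coupling of an 8-iodoflavanone with 2-methylbut-1-en-3-yne and syn semireduction of the enyne.
- The pyranone ring C is opened at O1–C2 to an alkylidene β-ketoester (an activated chalcone), made by Knoevenagel condensation of a dihydrobenzofuran-5-carbaldehyde with an iodophloroglucinol β-ketoester.
- The strategy rests on the C2–C3 bond of the trans-2,3-diaryl-2,3-dihydrobenzofuran fused to ring B: an O-benzylic C2–H next to a diarylmethine C3–H. This bond is made by insertion of a diaryl carbene (from a benzophenone hydrazone) into the CH2 of an ortho 4-methoxybenzyl ether.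
- Ring order: the dihydrofuran ring first (on the bromoresorcinol arene), then ring C by asymmetric oxa-Michael closure, and the side chain last.

Key step: step 4

Assumption: the (R)-configured dirhodium catalyst and the quinidine-derived thiourea are taken, by analogy with simpler substrates, to give the 3R and 2S centres; if either sense proves opposite, the mirror-image or pseudoenantiomeric catalyst is used in the same step.

**Route**

Step 1
Reactants: 1 4-bromoresorcinol; 2 3,5-dimethoxybenzoyl chloride
Product: 3 (5-bromo-2,4-dihydroxyphenyl)(3,5-dimethoxyphenyl)methanone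
Conditions: BF3·OEt2 (excess), 1,4-dioxane, 80 °C; then H2O
Reagents that add atoms: none
Why: Friedel–Crafts C-acylation (by O-acylation and Fries-type migration under the boron Lewis acid) should occur at C6 of the resorcinol, ortho to one hydroxyl and para to the other, and leave the methyl ethers intact.

Step 2
Reactants: 3 (5-bromo-2,4-dihydroxyphenyl)(3,5-dimethoxyphenyl)methanone; 4 4-methoxybenzyl chloride
Product: 5 {5-bromo-2,4-bis[(4-methoxybenzyl)oxy]phenyl}(3,5-dimethoxyphenyl)methanone
Conditions: 4 (2.4 equiv), K2CO3, KI (cat.), DMF, 70 °C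
Reagents that add atoms: none
Why: Double Williamson etherification, in which heating overcomes the carbonyl-chelated ortho hydroxyl; the ortho ether supplies the future C2 and ring oxygen and the para ether only protects.

Step 3
Reactants: 5 {5-bromo-2,4-bis[(4-methoxybenzyl)oxy]phenyl}(3,5-dimethoxyphenyl)methanone
Product: 6 hydrazone of ketone 5 (expected as an E/Z mixture)
Conditions: N2H4·H2O (excess), AcOH (cat.), EtOH, 85 °C, sealed tube
Reagents that add atoms: hydrazine (as hydrate), NN
Why: Acid-catalysed condensation of the diaryl ketone with a large excess of hydrazine should give the N-unsubstituted hydrazone and suppress azine formation.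

Step 4
Reactants: 6 hydrazone of ketone 5
Product: 8 cis-(2S,3R)-5-bromo-3-(3,5-dimethoxyphenyl)-6-[(4-methoxybenzyl)oxy]-2-(4-methoxyphenyl)-2,3-dihydrobenzofuran, via diaryldiazomethane 7 (not isolated)
Conditions: MnO2 (8 equiv), MeCN, 0 °C; then Rh2(R-PTAD)4 [dirhodium tetrakis((R)-1-adamantyl-phthalimidoacetate), 1 mol%], 0 °C to rt
Reagents that add atoms: none
Why: Manganese dioxide dehydrogenates the hydrazone to diazo compound 7, the dirhodium tetracarboxylate expels N2 to form a donor/donor rhodium carbene, and the carbene carbon (future C3) inserts into a C–H bond of the ortho O–CH2–aryl group through a concerted, asynchronous, hydride-transfer-like transition state that forms the C2–C3 bond. The closest known reaction type is the enantioselective intramolecular C–H insertion of diaryl carbenes generated from ortho-benzyloxy benzophenone hydrazones under chiral dirhodium carboxylate catalysis, which is applied here to a new substrate. The dihydrofuran ring closes by 1,5-insertion, through a five-membered cyclic transition state comprising the carbene carbon, two arene carbons, the ether oxygen and the methylene carbon. C3 should be set as R by the chiral pocket of the phthalimidoacetate ligands (catalyst control), and C2 should arise cis to it (2S) because the compact insertion transition state places the two aryl groups on the same face; this kinetic C2 configuration is corrected in step 5. The step needs site selectivity for the ortho ether methylene over the remote para 4-methoxybenzyl ether, the methoxy C–H bonds, arene addition and azine or carbene-dimer formation. This is secured by the 1,5-relationship, by the hydridic character of a C–H flanked by the ether oxygen and the 4-methoxyphenyl ring, and by the attenuated electrophilicity of the donor/donor carbene, which also leaves the aryl bromide untouched.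

Step 5
Reactants: 8 cis-(2S,3R)-5-bromo-3-(3,5-dimethoxyphenyl)-6-[(4-methoxybenzyl)oxy]-2-(4-methoxyphenyl)-2,3-dihydrobenzofuran
Product: 9 trans-(2R,3R)-5-bromo-3-(3,5-dihydroxyphenyl)-2-(4-hydroxyphenyl)-2,3-dihydrobenzofuran-6-ol
Conditions: BBr3 (10 equiv), pentamethylbenzene (5 equiv), CH2Cl2, −78 °C to rt; then H2O
Reagents that add atoms: none
Why: Lewis-acid ether cleavage should remove the three methyl ethers and the 4-methoxybenzyl ether (its cation trapped by pentamethylbenzene in a Friedel–Crafts alkylation), while reversible ionisation of the benzylic C2–O bond to a 4-oxybenzyl cation lets the ring reclose to the more stable trans isomer, relayed from the untouched 3R centre.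

Step 6
Reactants: 9 trans-(2R,3R)-5-bromo-3-(3,5-dihydroxyphenyl)-2-(4-hydroxyphenyl)-2,3-dihydrobenzofuran-6-ol
Product: 10 trans-(2R,3R)-5-bromo-3-[3,5-bis(methoxymethoxy)phenyl]-6-(methoxymethoxy)-2-[4-(methoxymethoxy)phenyl]-2,3-dihydrobenzofuran
Conditions: MOMCl (6 equiv), i-Pr2NEt, CH2Cl2, 0 °C to rt
Reagents that add atoms: chloromethyl methyl ether, COCCl
Why: O-alkylation of all four phenols to MOM acetals under a mild amine base, which cannot disturb the benzylic stereocentres.

Step 7
Reactants: 10 trans-(2R,3R)-5-bromo-3-[3,5-bis(methoxymethoxy)phenyl]-6-(methoxymethoxy)-2-[4-(methoxymethoxy)phenyl]-2,3-dihydrobenzofuran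
Product: 12 trans-(2R,3R)-3-[3,5-bis(methoxymethoxy)phenyl]-6-(methoxymethoxy)-2-[4-(methoxymethoxy)phenyl]-2,3-dihydrobenzofuran-5-carbaldehyde, via aryllithium 11 (not isolated)
Conditions: n-BuLi (1.1 equiv), THF, −78 °C; DMF, −78 to 0 °C; aq. NH4Cl
Reagents that add atoms: n-butyllithium, [Li]CCCC (the lithium of 11); N,N-dimethylformamide, CN(C)C=O
Why: Bromine–lithium exchange, faster at −78 °C than any benzylic or ortho deprotonation and giving an aryllithium chelated by the neighbouring MOM ether, followed by formylation with DMF.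

Step 8
Reactants: 13 methyl 2,4,6-trihydroxybenzoate
Product: 14 methyl 2-hydroxy-4,6-bis(methoxymethoxy)benzoate
Conditions: MOMCl (2.2 equiv), i-Pr2NEt, CH2Cl2, 0 °C to rt
Reagents that add atoms: chloromethyl methyl ether, COCCl
Why: Selective O-alkylation: the 4-hydroxyl and one ortho hydroxyl react, and the remaining ortho hydroxyl, hydrogen-bonded to the ester carbonyl, should stay free.

Step 9
Reactants: 14 methyl 2-hydroxy-4,6-bis(methoxymethoxy)benzoate
Product: 15 methyl 2-hydroxy-3-iodo-4,6-bis(methoxymethoxy)benzoate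
Conditions: NIS (1.05 equiv), DMF, 0 °C to rt, dark
Reagents that add atoms: N-iodosuccinimide, O=C1CCC(=O)N1I
Why: Electrophilic aromatic iodination should go ortho to the free phenol, as in the related 2-hydroxy-4,6-dialkoxyaryl ketones, because the other open position is crowded between two MOM ethers; this puts iodine next to the oxygen that later becomes O1.

Step 10
Reactants: 15 methyl 2-hydroxy-3-iodo-4,6-bis(methoxymethoxy)benzoate; 16 tert-butyl acetate
Product: 17 tert-butyl 3-[2-hydroxy-3-iodo-4,6-bis(methoxymethoxy)phenyl]-3-oxopropanoate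
Conditions: LDA (4.4 equiv), 16 (4.5 equiv), THF, −78 °C; then 15, −78 to 0 °C; aq. NH4Cl
Reagents that add atoms: none
Why: Crossed Claisen condensation: excess lithium enolate first deprotonates the phenol, then adds to the lithium-chelated ester, and the product is held as its phenoxide/ketoester-enolate dianion until work-up.

Step 11
Reactants: 12 trans-(2R,3R)-dihydrobenzofuran-5-carbaldehyde tetra-MOM ether; 17 tert-butyl 3-[2-hydroxy-3-iodo-4,6-bis(methoxymethoxy)phenyl]-3-oxopropanoate
Product: 18 tert-butyl 2-[2-hydroxy-3-iodo-4,6-bis(methoxymethoxy)benzoyl]-3-[(2R,3R)-3-[3,5-bis(methoxymethoxy)phenyl]-6-(methoxymethoxy)-2-[4-(methoxymethoxy)phenyl]-2,3-dihydrobenzofuran-5-yl]prop-2-enoate (expected as an E/Z mixture)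
Conditions: piperidine (20 mol%), AcOH (20 mol%), 4 Å molecular sieves, toluene, rt to 40 °C
Reagents that add atoms: none
Why: Knoevenagel condensation through iminium activation of the electron-rich aldehyde; the single free phenol is chelated to the ketone and flanked by iodine, so uncatalysed ring closure should be slow.

Step 12
Reactants: 18 alkylidene β-ketoester
Product: 19 tert-butyl (2S)-2-[(2R,3R)-3-[3,5-bis(methoxymethoxy)phenyl]-6-(methoxymethoxy)-2-[4-(methoxymethoxy)phenyl]-2,3-dihydrobenzofuran-5-yl]-8-iodo-5,7-bis(methoxymethoxy)-4-oxochromane-3-carboxylate (C3 epimer/enol mixture, carried on without chromatography)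
Conditions: N-[3,5-bis(trifluoromethyl)phenyl]-N'-[(9R)-6'-methoxycinchonan-9-yl]thiourea (quinidine-derived, 10–15 mol%), toluene, −25 °C
Reagents that add atoms: none
Why: Bifunctional organocatalytic intramolecular oxa-Michael addition (6-endo-trig): the thiourea binds the ketoester while the quinuclidine delivers the phenol to one face of the alkylidene, so the new C2 centre should be set as S under catalyst control, remote from the dihydrobenzofuran centres.

Step 13
Reactants: 19 tert-butyl (2S)-4-oxochromane-3-carboxylate hexa-MOM ether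
Product: 20 (2S)-2-[(2R,3R)-3-(3,5-dihydroxyphenyl)-6-hydroxy-2-(4-hydroxyphenyl)-2,3-dihydrobenzofuran-5-yl]-5,7-dihydroxy-8-iodochroman-4-one
Conditions: aq. HCl (3 M), THF, 50 °C
Reagents that add atoms: none
Why: Acid hydrolysis cleaves the tert-butyl ester by alkyl–oxygen fission, the β-keto acid decarboxylates at 50 °C and the six aryl MOM acetals hydrolyse in the same medium; no alcohol cosolvent is used so the acid cannot be re-esterified, and since the pyranone ring opens chiefly by a base-mediated E1cB path the 2S centre should persist.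

Step 14
Reactants: 20 (2S)-8-iodoflavanone hexaol
Product: 21 (2S)-5,7-diacetoxy-2-[(2R,3R)-6-acetoxy-2-(4-acetoxyphenyl)-3-(3,5-diacetoxyphenyl)-2,3-dihydrobenzofuran-5-yl]-8-iodochroman-4-one
Conditions: Ac2O, pyridine, 0 °C to rt
Reagents that add atoms: acetic anhydride, CC(=O)OC(C)=O
Why: O-acetylation of all six phenols, which masks the 7-hydroxyl that would otherwise cyclise onto the alkyne of the next step and removes the free phenols that could open ring C under amine base.

Step 15
Reactants: 21 hexaacetate of the 8-iodoflavanone; 22 2-methylbut-1-en-3-yne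
Product: 23 (2S)-5,7-diacetoxy-2-[(2R,3R)-6-acetoxy-2-(4-acetoxyphenyl)-3-(3,5-diacetoxyphenyl)-2,3-dihydrobenzofuran-5-yl]-8-(3-methylbut-3-en-1-yn-1-yl)chroman-4-one
Conditions: 22 (5 equiv), PdCl2(PPh3)2 (5 mol%), CuI (10 mol%), Et3N, THF, rt to 40 °C, sealed vessel
Reagents that add atoms: none
Why: Sonogashira coupling: oxidative addition of the aryl iodide to zerovalent palladium, transfer of the copper acetylide and reductive elimination, under conditions mild enough for the aryl acetates and the flavanone centre.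

Step 16
Reactants: 23 8-enynyl flavanone hexaacetate
Product: 24 (2S)-5,7-diacetoxy-2-[(2R,3R)-6-acetoxy-2-(4-acetoxyphenyl)-3-(3,5-diacetoxyphenyl)-2,3-dihydrobenzofuran-5-yl]-8-[(1Z)-3-methylbuta-1,3-dien-1-yl]chroman-4-one
Conditions: Zn dust activated with Cu(OAc)2 and AgNO3, MeOH–H2O–THF, rt to 40 °C
Reagents that add atoms: none
Why: Zinc-mediated syn semireduction of a conjugated enyne (Boland-type reduction) adds two hydrogens to the same face of the triple bond, giving the Z alkene without reducing the ketone or the terminal alkene; any acetate lost here is inconsequential because step 17 removes all of them.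

Step 17
Reactants: 24 (Z)-dienyl flavanone hexaacetate
Product: 25 (2S)-2-[(2R,3R)-3-(3,5-dihydroxyphenyl)-6-hydroxy-2-(4-hydroxyphenyl)-2,3-dihydrobenzofuran-5-yl]-5,7-dihydroxy-8-[(1Z)-3-methylbuta-1,3-dien-1-yl]chroman-4-one (CNP0284772.1)
Conditions: NH4OAc (excess), MeOH–H2O (4:1), rt
Reagents that add atoms: none
Why: Near-neutral transesterification of the aryl acetates, which avoids the acid that would cyclise the 7-hydroxyl onto the diene and the strong base that would open ring C.

**Compound list**
1 | 4-bromoresorcinol | Oc1ccc(Br)c(O)c1 | starting material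
2 | 3,5-dimethoxybenzoyl chloride | COc1cc(OC)cc(C(=O)Cl)c1 | starting material
3 | (5-bromo-2,4-dihydroxyphenyl)(3,5-dimethoxyphenyl)methanone | COc1cc(OC)cc(c1)C(=O)c1cc(Br)c(O)cc1O | intermediate
4 | 4-methoxybenzyl chloride | COc1ccc(CCl)cc1 | starting material
5 | {5-bromo-2,4-bis[(4-methoxybenzyl)oxy]phenyl}(3,5-dimethoxyphenyl)methanone | COc1cc(OC)cc(c1)C(=O)c1cc(Br)c(OCc2ccc(OC)cc2)cc1OCc1ccc(OC)cc1 | intermediate
6 | hydrazone of ketone 5 | COc1cc(OC)cc(c1)C(=NN)c1cc(Br)c(OCc2ccc(OC)cc2)cc1OCc1ccc(OC)cc1 | intermediate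
7 | 1-bromo-5-[diazo(3,5-dimethoxyphenyl)methyl]-2,4-bis[(4-methoxybenzyl)oxy]benzene | COc1cc(OC)cc(c1)C(=[N+]=[N-])c1cc(Br)c(OCc2ccc(OC)cc2)cc1OCc1ccc(OC)cc1 | intermediate
8 | cis-(2S,3R)-5-bromo-3-(3,5-dimethoxyphenyl)-6-[(4-methoxybenzyl)oxy]-2-(4-methoxyphenyl)-2,3-dihydrobenzofuran | Brc1cc2c(cc1OCc1ccc(OC)cc1)O[C@H](c1ccc(OC)cc1)[C@@H]2c1cc(OC)cc(OC)c1 | intermediate
9 | trans-(2R,3R)-5-bromo-3-(3,5-dihydroxyphenyl)-2-(4-hydroxyphenyl)-2,3-dihydrobenzofuran-6-ol | Brc1cc2c(cc1O)O[C@@H](c1ccc(O)cc1)[C@@H]2c1cc(O)cc(O)c1 | intermediate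
10 | trans-(2R,3R)-5-bromo-3-[3,5-bis(methoxymethoxy)phenyl]-6-(methoxymethoxy)-2-[4-(methoxymethoxy)phenyl]-2,3-dihydrobenzofuran | Brc1cc2c(cc1OCOC)O[C@@H](c1ccc(OCOC)cc1)[C@@H]2c1cc(OCOC)cc(OCOC)c1 | intermediate
11 | 5-lithio analogue of 10 (aryllithium) | [Li]c1cc2c(cc1OCOC)O[C@@H](c1ccc(OCOC)cc1)[C@@H]2c1cc(OCOC)cc(OCOC)c1 | intermediate
12 | trans-(2R,3R)-3-[3,5-bis(methoxymethoxy)phenyl]-6-(methoxymethoxy)-2-[4-(methoxymethoxy)phenyl]-2,3-dihydrobenzofuran-5-carbaldehyde | O=Cc1cc2c(cc1OCOC)O[C@@H](c1ccc(OCOC)cc1)[C@@H]2c1cc(OCOC)cc(OCOC)c1 | intermediate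
13 | methyl 2,4,6-trihydroxybenzoate | COC(=O)c1c(O)cc(O)cc1O | starting material
14 | methyl 2-hydroxy-4,6-bis(methoxymethoxy)benzoate | COC(=O)c1c(O)cc(OCOC)cc1OCOC | intermediate
15 | methyl 2-hydroxy-3-iodo-4,6-bis(methoxymethoxy)benzoate | COC(=O)c1c(O)c(I)c(OCOC)cc1OCOC | intermediate
16 | tert-butyl acetate | CC(=O)OC(C)(C)C | starting material
17 | tert-butyl 3-[2-hydroxy-3-iodo-4,6-bis(methoxymethoxy)phenyl]-3-oxopropanoate | CC(C)(C)OC(=O)CC(=O)c1c(O)c(I)c(OCOC)cc1OCOC | intermediate
18 | alkylidene β-ketoester from 12 and 17 (E/Z mixture) | CC(C)(C)OC(=O)C(=Cc1cc2c(cc1OCOC)O[C@@H](c1ccc(OCOC)cc1)[C@@H]2c1cc(OCOC)cc(OCOC)c1)C(=O)c1c(O)c(I)c(OCOC)cc1OCOC | intermediate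
19 | tert-butyl (2S)-2-(dihydrobenzofuran-5-yl)-8-iodo-5,7-bis(methoxymethoxy)-4-oxochromane-3-carboxylate, hexa-MOM ether | Ic1c(OCOC)cc(OCOC)c2c1O[C@H](c1cc3c(cc1OCOC)O[C@@H](c1ccc(OCOC)cc1)[C@@H]3c1cc(OCOC)cc(OCOC)c1)C(C(=O)OC(C)(C)C)C2=O | intermediate
20 | (2S)-2-[(2R,3R)-3-(3,5-dihydroxyphenyl)-6-hydroxy-2-(4-hydroxyphenyl)-2,3-dihydrobenzofuran-5-yl]-5,7-dihydroxy-8-iodochroman-4-one | Ic1c(O)cc(O)c2c1O[C@H](c1cc3c(cc1O)O[C@@H](c1ccc(O)cc1)[C@@H]3c1cc(O)cc(O)c1)CC2=O | intermediate
21 | hexaacetate of 20 | Ic1c(OC(C)=O)cc(OC(C)=O)c2c1O[C@H](c1cc3c(cc1OC(C)=O)O[C@@H](c1ccc(OC(C)=O)cc1)[C@@H]3c1cc(OC(C)=O)cc(OC(C)=O)c1)CC2=O | intermediate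
22 | 2-methylbut-1-en-3-yne | C=C(C)C#C | starting material
23 | 8-(3-methylbut-3-en-1-yn-1-yl) flavanone hexaacetate | C=C(C)C#Cc1c(OC(C)=O)cc(OC(C)=O)c2c1O[C@H](c1cc3c(cc1OC(C)=O)O[C@@H](c1ccc(OC(C)=O)cc1)[C@@H]3c1cc(OC(C)=O)cc(OC(C)=O)c1)CC2=O | intermediate
24 | 8-[(1Z)-3-methylbuta-1,3-dien-1-yl] flavanone hexaacetate | C=C(C)/C=C\c1c(OC(C)=O)cc(OC(C)=O)c2c1O[C@H](c1cc3c(cc1OC(C)=O)O[C@@H](c1ccc(OC(C)=O)cc1)[C@@H]3c1cc(OC(C)=O)cc(OC(C)=O)c1)CC2=O | intermediate
25 | CNP0284772.1 | C=C(C)/C=C\c1c(O)cc(O)c2c1O[C@H](c1cc3c(cc1O)O[C@@H](c1ccc(O)cc1)[C@@H]3c1cc(O)cc(O)c1)CC2=O | target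

**Step count and risks**

Total step count: 17. Longest linear sequence: 14 steps (steps 1–7, then 11–17); the ring A fragment takes steps 8–10.

Steps most likely to fail:

1. Step 12. The oxa-Michael addition may show poor facial selectivity, because the catalyst must override a bulky, chiral, ortho-substituted and electron-rich β-aryl group, and the adduct may revert by retro-Michael reaction before the ester is removed. Fallback: setting out from 18, the ring is closed without stereocontrol by an achiral amine (Et3N, toluene, rt), which should give 19 together with its 2R epimer, tert-butyl (2R)-8-iodo-4-oxochromane-3-carboxylate hexa-MOM ether F1. The mixture is taken through the conditions of step 13 to 20 and the (2R)-8-iodoflavanone hexaol F2. These two are diastereomers, because the dihydrobenzofuran centres are fixed, and are to be separated by preparative reversed-phase HPLC. The route is rejoined at 20.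

2. Step 10. The enolate may fail to add to an ester carbonyl that is flanked by two ortho substituents and deactivated by the adjacent phenoxide, so that the ester is returned while the acetate enolate self-condenses. Fallback: setting out from 15, the ester is saponified (KOH, aqueous DMSO, 80 °C; cold, mildly acidic work-up) to 2-hydroxy-3-iodo-4,6-bis(methoxymethoxy)benzoic acid F3. The acid is activated with carbonyldiimidazole (THF, rt) as 1-[2-hydroxy-3-iodo-4,6-bis(methoxymethoxy)benzoyl]imidazole F4. This is treated with the magnesium enolate of mono-tert-butyl malonate (half-ester, MgCl2, Et3N, THF, rt to 40 °C) in a decarboxylative Claisen condensation, which is driven by loss of CO2 and uses a far more electrophilic acyl donor. The route is rejoined at 17.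

3. Step 13. Hot aqueous acid may remove iodine from the very electron-rich ring A by ipso-protonation, may erode C2 by opening ring C at the doubly oxygen-activated benzylic position, and may let liberated formaldehyde alkylate the phloroglucinol ring. Fallback: setting out from 19, protic hydrolysis is replaced by aprotic silyl transfer. TMSOTf and 2,2'-bipyridyl (CH2Cl2, 0 °C) should convert each aryl MOM ether into the aryl silyl ether, with the acetal carbon captured as a bipyridinium salt and not released as formaldehyde, and the tert-butyl ester into the silyl ester, giving trimethylsilyl (2S)-8-iodo-4-oxo-hexakis(trimethylsilyloxy)chromane-3-carboxylate F5. Water in THF at rt then liberates the (2S)-8-iodo-4-oxochromane-3-carboxylic acid hexaol F6, which loses CO2 on warming to 40 °C. The route is rejoined at 20.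

**Further compounds**
F1 | step 12 | tert-butyl (2R)-2-(dihydrobenzofuran-5-yl)-8-iodo-5,7-bis(methoxymethoxy)-4-oxochromane-3-carboxylate, hexa-MOM ether (2R epimer of 19) | Ic1c(OCOC)cc(OCOC)c2c1O[C@@H](c1cc3c(cc1OCOC)O[C@@H](c1ccc(OCOC)cc1)[C@@H]3c1cc(OCOC)cc(OCOC)c1)C(C(=O)OC(C)(C)C)C2=O
F2 | step 12 | (2R)-2-[(2R,3R)-3-(3,5-dihydroxyphenyl)-6-hydroxy-2-(4-hydroxyphenyl)-2,3-dihydrobenzofuran-5-yl]-5,7-dihydroxy-8-iodochroman-4-one (2R epimer of 20) | Ic1c(O)cc(O)c2c1O[C@@H](c1cc3c(cc1O)O[C@@H](c1ccc(O)cc1)[C@@H]3c1cc(O)cc(O)c1)CC2=O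
F3 | step 10 | 2-hydroxy-3-iodo-4,6-bis(methoxymethoxy)benzoic acid | OC(=O)c1c(O)c(I)c(OCOC)cc1OCOC
F4 | step 10 | 1-[2-hydroxy-3-iodo-4,6-bis(methoxymethoxy)benzoyl]imidazole | O=C(c1c(O)c(I)c(OCOC)cc1OCOC)n1ccnc1
F5 | step 13 | trimethylsilyl (2S)-8-iodo-4-oxo-hexakis(trimethylsilyloxy)chromane-3-carboxylate (all six phenols as trimethylsilyl ethers) | Ic1c(O[Si](C)(C)C)cc(O[Si](C)(C)C)c2c1O[C@H](c1cc3c(cc1O[Si](C)(C)C)O[C@@H](c1ccc(O[Si](C)(C)C)cc1)[C@@H]3c1cc(O[Si](C)(C)C)cc(O[Si](C)(C)C)c1)C(C(=O)O[Si](C)(C)C)C2=O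
F6 | step 13 | (2S)-2-[(2R,3R)-3-(3,5-dihydroxyphenyl)-6-hydroxy-2-(4-hydroxyphenyl)-2,3-dihydrobenzofuran-5-yl]-5,7-dihydroxy-8-iodo-4-oxochromane-3-carboxylic acid | Ic1c(O)cc(O)c2c1O[C@H](c1cc3c(cc1O)O[C@@H](c1ccc(O)cc1)[C@@H]3c1cc(O)cc(O)c1)C(C(=O)O)C2=O
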